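The carbocycle C3a–C4–C5–C6–C7–C7a (1-benzofuran numbering, ring A) is a 3-alkoxy-4,4-disubstituted 6-methoxycyclohex-2-enone, that is, a 3-alkoxycyclobutenone (C6, C7, C7a, C3a) into whose C3a–C6 bond the two carbons C4 and C5 of a 1-methoxyvinyl unit have been inserted. The key step adds 1-methoxyvinyllithium to a bicyclic cyclobutenone that already holds the dihydrofuran ring B; the cyclobutenoxide opens (4π) and recloses (6π) to the cyclohexenone, creating quaternary C3a and C5 in one operation and giving the target directly. The cyclobutenone comes from a ketene [2+2] cycloaddition onto a 2,3-dihydrofuran built from (S)-γ-valerolactone.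

Key step: step 8

Remark: the atom labels of the target (O1, C2, C3, C3a, C4–C7, C7a) are used for the corresponding atoms of all intermediates; Ar = 3,4,5-trimethoxyphenyl; compounds 1 and 5 (as its THF solution) are taken as commercial.

Step 1
Reactants: 1 (S)-γ-valerolactone
Product: 4 (S)-5-methylfuran-2(5H)-one, via selenide 2 (not isolated), via selenoxide 3 (not isolated)
Conditions: LiN(i-Pr)2, THF, −78 °C; PhSeBr, −78 °C; then 30% H2O2, pyridine, CH2Cl2, 0 °C → rt
Reagents that add atoms: none
Why: α-Selenenylation of the lithium lactone enolate and selenoxide syn-elimination (only the C3 hydrogens are β to selenium) should give the conjugated butenolide without touching the C2 stereocentre.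

Step 2
Reactants: 4 (S)-5-methylfuran-2(5H)-one; 5 3,4,5-trimethoxyphenylmagnesium bromide
Product: 7 (3R,4S,5S)-3-allyl-5-methyl-4-(3,4,5-trimethoxyphenyl)oxolan-2-one, via magnesium enolate 6 (not isolated)
Conditions: 5 (1.3 equiv), CuBr·SMe2 (10 mol%), THF, −78 → −40 °C; then allyl bromide, DMPU, −40 → 0 °C; aq NH4Cl
Reagents that add atoms: allyl bromide, C=CCBr
Why: Copper-catalysed 1,4-addition of the aryl Grignard reagent should occur anti to the C2 methyl group, setting C3 trans to it, and the magnesium enolate 6 is then allylated at C3a trans to the aryl group (tandem conjugate addition–enolate alkylation); the C3a configuration is inconsequential because it is erased in step 4.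

Step 3
Reactants: 7 (3R,4S,5S)-3-allyl-5-methyl-4-(3,4,5-trimethoxyphenyl)oxolan-2-one
Product: 8 (3R,4S,5S)-3-allyl-5-methyl-4-(3,4,5-trimethoxyphenyl)oxolan-2-ol (anomeric mixture)
Conditions: i-Bu2AlH (1.1 equiv), CH2Cl2, −78 °C; aq potassium sodium tartrate work-up
Reagents that add atoms: none
Why: Reduction of a γ-lactone with one equivalent of i-Bu2AlH at −78 °C stops at the aluminium hemiacetal and should give the lactol without touching the allyl group or the stereocentres.

Step 4
Reactants: 8 (3R,4S,5S)-3-allyl-5-methyl-4-(3,4,5-trimethoxyphenyl)oxolan-2-ol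
Product: 10 (2S,3R)-4-allyl-2-methyl-3-(3,4,5-trimethoxyphenyl)-2,3-dihydrofuran, via anomeric mesylate 9 (not isolated)
Conditions: MeSO2Cl, Et3N, CH2Cl2, 0 °C → reflux
Reagents that add atoms: none
Why: Mesylation of the anomeric hydroxyl and triethylamine-induced loss of methanesulfonate and the C3a hydrogen (lactol dehydration) should give the trisubstituted cyclic enol ether with C2 and C3 untouched.

Step 5
Reactants: 10 (2S,3R)-4-allyl-2-methyl-3-(3,4,5-trimethoxyphenyl)-2,3-dihydrofuran
Product: 11 (1S,3S,4R,5R)-5-allyl-7,7-dichloro-3-methyl-4-(3,4,5-trimethoxyphenyl)-2-oxabicyclo[3.2.0]heptan-6-one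
Conditions: Cl3CCOCl, Zn(Cu) couple, Et2O/DME, rt, slow addition
Reagents that add atoms: dichloroketene, ClC(Cl)=C=O (made in the flask from trichloroacetyl chloride, ClC(Cl)(Cl)C(Cl)=O, and zinc)
Why: The thermal ketene–alkene [2+2] cycloaddition of dichloroketene with the electron-rich enol ether should be regioselective (carbonyl carbon to nucleophilic C3a, CCl2 to oxygen-bearing C7a) and should occur on the face anti to the neighbouring aryl group, giving the cis-fused cyclobutanone with allyl cis to aryl, while the unactivated allyl double bond reacts far more slowly.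

Step 6
Reactants: 11 (1S,3S,4R,5R)-5-allyl-7,7-dichloro-3-methyl-4-(3,4,5-trimethoxyphenyl)-2-oxabicyclo[3.2.0]heptan-6-one
Product: 12 (1R,3S,4R,5R)-5-allyl-3-methyl-4-(3,4,5-trimethoxyphenyl)-2-oxabicyclo[3.2.0]heptan-6-one
Conditions: Zn dust, NH4Cl, MeOH, rt
Reagents that add atoms: none
Why: Reductive dechlorination of an α,α-dichlorocyclobutanone with zinc in a buffered protic medium is the standard follow-up of a dichloroketene cycloaddition and should leave the ether, the alkene and all stereocentres untouched.

Step 7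
Reactants: 12 (1R,3S,4R,5R)-5-allyl-3-methyl-4-(3,4,5-trimethoxyphenyl)-2-oxabicyclo[3.2.0]heptan-6-one
Product: 14 (3S,4R,5R)-5-allyl-3-methyl-4-(3,4,5-trimethoxyphenyl)-2-oxabicyclo[3.2.0]hept-1(7)-en-6-one, via silyl enol ether 13 (not isolated)
Conditions: LiN(i-Pr)2, Me3SiCl, THF, −78 °C; then Pd(OAc)2 (1.05 equiv), MeCN, rt
Reagents that add atoms: none
Why: In this Saegusa–Ito oxidation the ketone can enolise only towards C7 (C3a is quaternary), and the divalent-palladium enolate formed from 13 on the convex face should undergo syn β-hydride elimination of the cis C7a–H to give the push–pull-stabilised 3-alkoxycyclobutenone.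

Step 8
Reactants: 14 (3S,4R,5R)-5-allyl-3-methyl-4-(3,4,5-trimethoxyphenyl)-2-oxabicyclo[3.2.0]hept-1(7)-en-6-one
Product: 18 (2S,3R,3aR,5R)-3a-allyl-5-methoxy-2-methyl-3-(3,4,5-trimethoxyphenyl)-3,3a,4,5-tetrahydro-1-benzofuran-6(2H)-one, via lithium cyclobutenoxide 15 (not isolated), via trienolate 16 (not isolated), via dienolate 17 (not isolated)
Conditions: CH2=CHOMe, t-BuLi, THF, −78 → 0 °C; add 14, −78 °C → rt (40 °C if needed); MeOH, rt; aq NH4Cl
Reagents that add atoms: 1-methoxyvinyllithium, [Li]C(=C)OC (made in the flask from methyl vinyl ether, C=COC, and t-BuLi)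
Why: 1-Methoxyvinyllithium should add 1,2 to the strained vinylogous-ester carbonyl C6 of 14 on the face anti to the allyl group, giving alkoxide 15 with the oxide cis to allyl. On warming, oxy-anion-accelerated conrotatory 4π opening of the cyclobutene breaks the C3a–C6 bond with the oxide turning outward, which sends the 1-methoxyvinyl and allyl groups inward and keeps ring-bound C3 outward, so that trienolate 16 has the cis central C6=C7 bond needed for closure. Ring A then closes by thermal disrotatory 6π electrocyclisation (new C4–C3a bond), accelerated by the 2-oxido substituent, to dienolate 17, which is protonated at C5. The closest known reaction type is the two-carbon ring expansion of cyclobutenones to cyclohexenones by alkenyllithium addition, 4π opening and 6π closure, a relative of the thermal rearrangement of 4-alkenylcyclobutenones. C3a is set by 1,2-induction from C3 (C4 bonds to the face of the C3a=C7a double bond anti to the aryl group, leaving allyl cis to aryl), and C5 is set under thermodynamic control during the methoxide equilibration, the methoxy group taking the pseudo-equatorial position trans to the pseudo-axial allyl group to avoid a 1,3-diaxial contact. The step needs 1,2- rather than 1,4-addition (hard organolithium, strained ketone) and a matched torquoselectivity (anti-to-allyl addition plus the ring B tether); the C3a configuration of 14 is erased and re-made, so only C2 and C3 carry the stereochemical information.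

Compound list
1 | (S)-γ-valerolactone, (5S)-5-methyloxolan-2-one | C[C@@H]1OC(=O)CC1 | starting material
2 | (5S)-5-methyl-3-(phenylselanyl)oxolan-2-one, mixture at the selenium-bearing carbon | C[C@@H]1OC(=O)C([Se]c2ccccc2)C1 | intermediate
3 | (5S)-5-methyl-3-(phenylseleninyl)oxolan-2-one | C[C@@H]1OC(=O)C([Se](=O)c2ccccc2)C1 | intermediate
4 | (S)-5-methylfuran-2(5H)-one | C[C@@H]1OC(=O)C=C1 | intermediate
5 | 3,4,5-trimethoxyphenylmagnesium bromide | COc1cc([Mg]Br)cc(OC)c1OC | starting material
6 | bromomagnesium enolate of (4S,5S)-5-methyl-4-(3,4,5-trimethoxyphenyl)oxolan-2-one | C[C@@H]1OC(O[Mg]Br)=C[C@H]1c1cc(OC)c(OC)c(OC)c1 | intermediate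
7 | (3R,4S,5S)-3-allyl-5-methyl-4-(3,4,5-trimethoxyphenyl)oxolan-2-one (all-trans lactone) | O=C1O[C@@H](C)[C@H](c2cc(OC)c(OC)c(OC)c2)[C@H]1CC=C | intermediate
8 | (3R,4S,5S)-3-allyl-5-methyl-4-(3,4,5-trimethoxyphenyl)oxolan-2-ol (lactol, anomeric mixture) | OC1O[C@@H](C)[C@H](c2cc(OC)c(OC)c(OC)c2)[C@H]1CC=C | intermediate
9 | anomeric methanesulfonate of lactol 8 | CS(=O)(=O)OC1O[C@@H](C)[C@H](c2cc(OC)c(OC)c(OC)c2)[C@H]1CC=C | intermediate
10 | (2S,3R)-4-allyl-2-methyl-3-(3,4,5-trimethoxyphenyl)-2,3-dihydrofuran | C=CCC1=CO[C@@H](C)[C@@H]1c1cc(OC)c(OC)c(OC)c1 | intermediate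
11 | (1S,3S,4R,5R)-5-allyl-7,7-dichloro-3-methyl-4-(3,4,5-trimethoxyphenyl)-2-oxabicyclo[3.2.0]heptan-6-one (cis-fused, allyl cis to aryl) | C=CC[C@]12C(=O)C(Cl)(Cl)[C@H]1O[C@@H](C)[C@@H]2c1cc(OC)c(OC)c(OC)c1 | intermediate
12 | (1R,3S,4R,5R)-5-allyl-3-methyl-4-(3,4,5-trimethoxyphenyl)-2-oxabicyclo[3.2.0]heptan-6-one | C=CC[C@]12C(=O)C[C@H]1O[C@@H](C)[C@@H]2c1cc(OC)c(OC)c(OC)c1 | intermediate
13 | trimethylsilyl enol ether of 12 (C6=C7) | C=CC[C@]12C(O[Si](C)(C)C)=C[C@H]1O[C@@H](C)[C@@H]2c1cc(OC)c(OC)c(OC)c1 | intermediate
14 | (3S,4R,5R)-5-allyl-3-methyl-4-(3,4,5-trimethoxyphenyl)-2-oxabicyclo[3.2.0]hept-1(7)-en-6-one | C=CC[C@]12C(=O)C=C1O[C@@H](C)[C@@H]2c1cc(OC)c(OC)c(OC)c1 | intermediate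
15 | lithium alkoxide of the 1,2-adduct of 1-methoxyvinyllithium to 14 (oxide cis to allyl) | C=CC[C@]12[C@@](O[Li])(C(=C)OC)C=C1O[C@@H](C)[C@@H]2c1cc(OC)c(OC)c(OC)c1 | intermediate
16 | ring-opened lithium trienolate, 5-(3-lithiooxy-4-methoxypenta-1,3-dien-1-yl)-2,3-dihydrofuran with 1-methoxyvinyl cis to the dihydrofuran | C=CCC1=C(/C=C(/O[Li])C(=C)OC)O[C@@H](C)[C@@H]1c1cc(OC)c(OC)c(OC)c1 | intermediate
17 | lithium C5=C6 dienolate of 18 | C=CC[C@]12CC(OC)=C(O[Li])C=C1O[C@@H](C)[C@@H]2c1cc(OC)c(OC)c(OC)c1 | intermediate
18 | (2S,3R,3aR,5R)-3a-allyl-5-methoxy-2-methyl-3-(3,4,5-trimethoxyphenyl)-3,3a,4,5-tetrahydro-1-benzofuran-6(2H)-one | C=CC[C@]12C[C@@H](OC)C(=O)C=C1O[C@@H](C)[C@@H]2c1cc(OC)c(OC)c(OC)c1 | target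

Total step count: 8. Longest linear sequence: 8 steps (1 → 18).

Steps most likely to fail

Step 8. The addition may occur on the allyl face, which blocks the allowed oxide-outward ring opening. The hindered trienolate 16 may also be protonated or may decompose before the 6π closure, or equilibration at C5 may stay incomplete. The fallback sets out from 14 and comes back at 18, and it runs the cascade in neutral form. The 1,2-adduct of 1-methoxyvinyllithium and 14 is silylated at −78 °C with Me3SiCl to give the isolable tertiary trimethylsilyl ether F1. Heating in toluene at about 80 °C should then bring about conrotatory opening with the siloxy group outward and 6π closure to the silyl dienol ether F2. Cleavage of the silyl dienol ether with K2CO3 in MeOH protonates C5 under equilibrating conditions and should give 18.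

Step 7. β-Hydride elimination from the strained four-membered palladium enolate may be slow, so that the ketone is merely regenerated or the ring oxygen is lost by β-alkoxide elimination. The fallback sets out from 12 and comes back at 14, and it replaces the palladium step by a selenoxide elimination. LiN(i-Pr)2 and PhSeCl in THF at −78 °C should give the exo α-phenylselanyl ketone F3. Oxidation with H2O2/pyridine at 0 °C gives the selenoxide F4, whose syn-elimination towards the cis C7a–H should give 14.

Step 5. The zinc chloride formed may cause oligomerisation or hydrolysis of the acid-labile enol ether, and the cycloaddition at the trisubstituted double bond may be sluggish. The fallback sets out from 10 and comes back at 12, and it uses a zinc-free keteniminium [2+2] cycloaddition. N,N-Dimethylacetamide, (CF3SO2)2O and 2,4,6-collidine in ClCH2CH2Cl (0 °C → reflux) should give the cyclobutaniminium triflate F5 with the same regiochemistry and facial sense. Hydrolysis with aqueous NaHCO3 should give 12 directly, so that step 6 is no longer needed.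

Further compounds
F1 | step 8 | (3S,4R,5R)-5-allyl-6-(1-methoxyvinyl)-3-methyl-6-(trimethylsilyloxy)-4-(3,4,5-trimethoxyphenyl)-2-oxabicyclo[3.2.0]hept-1(7)-ene, siloxy cis to allyl | C=CC[C@]12[C@@](O[Si](C)(C)C)(C(=C)OC)C=C1O[C@@H](C)[C@@H]2c1cc(OC)c(OC)c(OC)c1
F2 | step 8 | (2S,3R,3aR)-3a-allyl-5-methoxy-2-methyl-6-(trimethylsilyloxy)-3-(3,4,5-trimethoxyphenyl)-2,3,3a,4-tetrahydro-1-benzofuran | C=CC[C@]12CC(OC)=C(O[Si](C)(C)C)C=C1O[C@@H](C)[C@@H]2c1cc(OC)c(OC)c(OC)c1
F3 | step 7 | exo-7-(phenylselanyl) derivative of 12 | C=CC[C@]12C(=O)[C@H]([Se]c3ccccc3)[C@H]1O[C@@H](C)[C@@H]2c1cc(OC)c(OC)c(OC)c1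
F4 | step 7 | exo-7-(phenylseleninyl) derivative of 12 | C=CC[C@]12C(=O)[C@H]([Se](=O)c3ccccc3)[C@H]1O[C@@H](C)[C@@H]2c1cc(OC)c(OC)c(OC)c1
F5 | step 5 | N,N-dimethyl cyclobutaniminium trifluoromethanesulfonate corresponding to ketone 12 | C=CC[C@]12C(=[N+](C)C)C[C@H]1O[C@@H](C)[C@@H]2c1cc(OC)c(OC)c(OC)c1.[O-]S(=O)(=O)C(F)(F)F
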